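**Retrosynthetic overview**
1. Target ⇒ ester reduction last; the polyene is closed by two Wittig unions (C11'=C12', then C11=C12) of the central C10 dialdehyde with a ring-end C20 phosphonium salt and a chain-end C20 phosphonium salt.
2. Chain end: the C2–C3 bond is made by a NiCl2(dme)/bis(oxazoline)-catalysed stereoconvergent coupling in which the α-carbon of a racemic α-bromo ketone (an enolonium equivalent) is joined to a tetraenylzirconium; this one step sets C2 (S). The C1 carbinol then comes from methyl addition.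
3. The tetraenyne for that coupling comes from a C6 enynol phosphonium salt and a C5 acetoxy aldehyde (Wittig).
4. Ring end: (R)-limonene oxide supplies C2' (R); oxidative ring cleavage, Wittig (side chain), Saucy–Marbet chain extension, cyclisation, then vinyl Grignard addition and phosphonium salt formation.
5. Ring order: the only ring made is the cyclohexene of the ring end, closed once (step 5) by proton-initiated cation–olefin cyclisation (C1'–C6' bond); limonene's own ring is opened in step 1.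

Assumption: the bis(oxazoline) antipode that gives the S centre in step 12 is chosen by analogy (its mirror image is used if the first run gives R), and Z isomers from the Wittig steps are equilibrated to E as written in the conditions.

**Ring-end fragment**

Step 1
Reactants: 1 (4R)-limonene 1,2-oxide (cis/trans mixture)
Product: 3 (3R)-6-oxo-3-(prop-1-en-2-yl)heptanal, via limonene-1,2-diol 2 (not isolated)
Conditions: H5IO6 (1.1 equiv), THF/H2O, 0 °C to rt
Reagents that add atoms: water, O
Why: Periodic acid hydrolyses the epoxide and cleaves the resulting 1,2-diol (Malaprade glycol cleavage) without touching the isopropenyl group, and the untouched C4 centre of limonene becomes C2' (R) of the target.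

Step 2
Reactants: 3 (3R)-6-oxo-3-(prop-1-en-2-yl)heptanal; 4 ethyl 2-(triphenyl-λ5-phosphanylidene)propanoate
Product: 5 ethyl (2E,5R)-2-methyl-8-oxo-5-(prop-1-en-2-yl)non-2-enoate
Conditions: CH2Cl2, rt, 16 h
Reagents that add atoms: ethyl 2-(triphenyl-λ5-phosphanylidene)propanoate (4), CCOC(=O)C(C)=P(c1ccccc1)(c1ccccc1)c1ccccc1
Why: The stabilised ylide reacts only with the aldehyde, not the methyl ketone (Wittig olefination), and gives the (E)-trisubstituted enoate that carries the side chain in an acid-stable form.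

Step 3
Reactants: 5 ethyl (2E,5R)-2-methyl-8-oxo-5-(prop-1-en-2-yl)non-2-enoate; 6 ethynylmagnesium bromide
Product: 7 ethyl (2E,5R)-8-hydroxy-2,8-dimethyl-5-(prop-1-en-2-yl)dec-2-en-9-ynoate (both C8 epimers)
Conditions: 6 (1.2 equiv), THF, −40 to 0 °C; aq. NH4Cl
Reagents that add atoms: ethynylmagnesium bromide (6), C#C[Mg]Br
Why: Grignard 1,2-addition to the methyl ketone is far faster than attack on the α-methyl conjugated ester at low temperature, and the new carbinol centre is lost in step 4.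

Step 4
Reactants: 7 ethyl (2E,5R)-8-hydroxy-2,8-dimethyl-5-(prop-1-en-2-yl)dec-2-en-9-ynoate; 8 2-methoxypropene
Product: 11 ethyl (2E,5R,10E)-2,8-dimethyl-12-oxo-5-(prop-1-en-2-yl)trideca-2,8,10-trienoate (8E/8Z mixture), via propargyl isopropenyl ether 9 (not isolated), via allenyl ketone 10 (not isolated)
Conditions: 8 (3 equiv), TsOH·H2O (0.5 mol%), toluene, sealed tube, 110 °C; then NaOEt (5 mol%), EtOH, 0 °C
Reagents that add atoms: 2-methoxypropene (8), COC(C)=C
Why: Saucy–Marbet reaction (acetal exchange, then propargyl Claisen rearrangement) gives the β-keto allene, which base isomerises into the conjugated dienone, the same route by which dehydrolinalool is turned into pseudoionone.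

Step 5
Reactants: 11 ethyl (2E,5R,10E)-2,8-dimethyl-12-oxo-5-(prop-1-en-2-yl)trideca-2,8,10-trienoate
Product: 12 ethyl (2E)-2-methyl-4-[(1R)-2,2,4-trimethyl-3-[(1E)-3-oxobut-1-en-1-yl]cyclohex-3-en-1-yl]but-2-enoate
Conditions: conc. H2SO4 (3 equiv), CH2Cl2, −20 °C, 15 min; ice/NaHCO3
Reagents that add atoms: none
Why: Proton-initiated cation–olefin cyclisation of the pseudoionone type: protonation of the isopropenyl group gives the C1' cation, the C5'=C6' bond closes the six-membered ring and proton loss gives the conjugated β-isomer, while the protonated enoate is not nucleophilic and C2' is not a reacting centre, so its R configuration is kept if ring closure outruns hydride shift.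

Step 6
Reactants: 12 ethyl (2E)-2-methyl-4-[(1R)-2,2,4-trimethyl-3-[(1E)-3-oxobut-1-en-1-yl]cyclohex-3-en-1-yl]but-2-enoate; 13 vinylmagnesium bromide
Product: 14 ethyl (2E)-4-[(1R)-3-[(1E)-3-hydroxy-3-methylpenta-1,4-dien-1-yl]-2,2,4-trimethylcyclohex-3-en-1-yl]-2-methylbut-2-enoate (both carbinol epimers)
Conditions: 13 (1.2 equiv), THF, −40 °C; aq. NH4Cl
Reagents that add atoms: vinylmagnesium bromide (13), C=C[Mg]Br
Why: Grignard 1,2-addition to the dienone (as in the vinyl-β-ionol synthesis) is chemoselective over the hindered conjugated ester at low temperature.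

Step 7
Reactants: 14 ethyl (2E)-4-[(1R)-3-[(1E)-3-hydroxy-3-methylpenta-1,4-dien-1-yl]-2,2,4-trimethylcyclohex-3-en-1-yl]-2-methylbut-2-enoate
Product: 15 [(2E,4E)-5-[(5R)-5-[(2E)-4-ethoxy-3-methyl-4-oxobut-2-en-1-yl]-2,6,6-trimethylcyclohex-1-en-1-yl]-3-methylpenta-2,4-dien-1-yl]triphenylphosphonium bromide
Conditions: PPh3·HBr (1.05 equiv), CH2Cl2, rt, 16 h; crystallise
Reagents that add atoms: triphenylphosphine hydrobromide, [PH+](c1ccccc1)(c1ccccc1)c1ccccc1.[Br-]
Why: Acid ionises the tertiary bis-allylic alcohol and PPh3 traps the delocalised cation at its primary terminus (SN1-type allylic substitution with transposition, the standard C15 salt synthesis), giving the 9'E salt.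

Step 8
Reactants: 15 ring-end phosphonium bromide; 16 (2E,4E,6E)-2,7-dimethylocta-2,4,6-trienedial
Product: 18 ethyl (2E)-2-methyl-4-[(1R)-2,2,4-trimethyl-3-[(1E,3E,5E,7E,9E,11E)-3,7,12-trimethyl-13-oxotrideca-1,3,5,7,9,11-hexaen-1-yl]cyclohex-3-en-1-yl]but-2-enoate, via phosphorus ylide 17 (not isolated)
Conditions: 16 (2 equiv), 1,2-epoxybutane/EtOH, reflux; then cat. I2, CH2Cl2, rt (Z to E)
Reagents that add atoms: (2E,4E,6E)-2,7-dimethylocta-2,4,6-trienedial (16), O=C/C(C)=C/C=C/C=C(C)/C=O
Why: Wittig mono-olefination of the symmetrical dialdehyde used in excess forms C11'=C12', and the epoxide acts as a neutral HBr scavenger so the ethyl ester survives.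

**Chain-end fragment**

Step 9
Reactants: 19 6-methylhept-5-en-2-one
Product: 21 rac-3-bromo-6-methylhept-5-en-2-one, via silyl enol ether 20 (not isolated)
Conditions: TMSOTf (1.1 equiv), Et3N (1.3 equiv), CH2Cl2, 0 °C to rt; then NBS (1.05 equiv), −78 °C; chromatography
Reagents that add atoms: N-bromosuccinimide, O=C1CCC(=O)N1Br
Why: Soft enolisation gives mainly the more substituted silyl enol ether, which NBS brominates at carbon faster than it attacks the prenyl alkene (α-bromination of a silyl enol ether); the minor 1-bromo isomer is removed and the centre is deliberately racemic.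

Step 10
Reactants: 22 (2E)-3-methylpent-2-en-4-yn-1-ol
Product: 23 [(2E)-3-methylpent-2-en-4-yn-1-yl]triphenylphosphonium bromide
Conditions: PPh3·HBr (1.0 equiv), MeOH, 40 °C, 24 h
Reagents that add atoms: triphenylphosphine hydrobromide, [PH+](c1ccccc1)(c1ccccc1)c1ccccc1.[Br-]
Why: The primary allylic alcohol ionises to a methyl- and alkynyl-stabilised allyl cation that PPh3 captures at the primary carbon (allylic phosphonium salt formation), retaining the E enyne.

Step 11
Reactants: 23 [(2E)-3-methylpent-2-en-4-yn-1-yl]triphenylphosphonium bromide; 24 (2E)-3-methyl-4-oxobut-2-en-1-yl acetate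
Product: 26 (2E,4E,6E)-3,7-dimethylnona-2,4,6-trien-8-yn-1-yl acetate, via phosphorus ylide 25 (not isolated)
Conditions: 1,2-epoxybutane, reflux, 18 h; then cat. I2, hexane, rt (Z to E)
Reagents that add atoms: (2E)-3-methyl-4-oxobut-2-en-1-yl acetate (24), O=C/C(C)=C/COC(C)=O
Why: Wittig olefination under base-free epoxide conditions forms C7=C8 without cleaving the acetate or deprotonating the terminal alkyne, the same type of union that joins a C15 salt to this C5 aldehyde industrially.

Step 12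
Reactants: 26 (2E,4E,6E)-3,7-dimethylnona-2,4,6-trien-8-yn-1-yl acetate; 21 rac-3-bromo-6-methylhept-5-en-2-one
Product: 28 (2E,4E,6E,8E,10S)-10-acetyl-3,7,13-trimethyltetradeca-2,4,6,8,12-pentaen-1-yl acetate, via alkenylzirconocene chloride 27 (not isolated)
Conditions: 26 (1.2 equiv), Cp2Zr(H)Cl (1.2 equiv), THF, rt, 30 min; then 21 (1.0 equiv), NiCl2(dme) (5 mol%), (4S,4'S)-2,2'-(propane-2,2-diyl)bis(4-phenyl-4,5-dihydrooxazole) (6.5 mol%), DME/THF, 10 °C, 24 h
Reagents that add atoms: rac-3-bromo-6-methylhept-5-en-2-one (21), CC(=O)C(Br)CC=C(C)C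
Why: Proposed new method: the α-bromo ketone acts as an enolonium equivalent, so the normally nucleophilic ketone α-carbon is joined to the nucleophilic alkenyl carbon made by syn hydrozirconation of the terminal alkyne; monovalent nickel abstracts bromine to give a planar α-keto radical (this erases the racemic centre, and the prenyl group offers no feasible ring closure), which recombines with the chiral alkenylnickel and reductively eliminates to set C2 as S under ligand control with the E geometry retained; the closest known reaction type is the nickel/bis(oxazoline)-catalysed stereoconvergent Negishi-type alkenylation of racemic α-bromo ketones with alkenylzirconium reagents, here extended to a methyl alkyl ketone and a tetraenylzirconium bearing an allylic acetate.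

Step 13
Reactants: 28 (2E,4E,6E,8E,10S)-10-acetyl-3,7,13-trimethyltetradeca-2,4,6,8,12-pentaen-1-yl acetate; 29 methylmagnesium bromide
Product: 30 (2E,4E,6E,8E,10S)-10-(2-hydroxypropan-2-yl)-3,7,13-trimethyltetradeca-2,4,6,8,12-pentaen-1-ol
Conditions: crude 28 added to 29 (5 equiv)/CeCl3 (1.5 equiv), THF, −78 to 0 °C; aq. NH4Cl
Reagents that add atoms: methylmagnesium bromide (29), C[Mg]Br
Why: Organocerium-mediated Grignard addition (Imamoto conditions) adds methyl to the ketone without enolising the doubly activated α-hydrogen, so C2 is neither epimerised nor moved into conjugation, and the excess Grignard reagent cleaves the acetate in the same pot.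

Step 14
Reactants: 30 (2E,4E,6E,8E,10S)-10-(2-hydroxypropan-2-yl)-3,7,13-trimethyltetradeca-2,4,6,8,12-pentaen-1-ol
Product: 31 [(2E,4E,6E,8E,10S)-10-(2-hydroxypropan-2-yl)-3,7,13-trimethyltetradeca-2,4,6,8,12-pentaen-1-yl]triphenylphosphonium bromide
Conditions: PPh3·HBr (1.0 equiv), MeOH, 0 °C to rt
Reagents that add atoms: triphenylphosphine hydrobromide, [PH+](c1ccccc1)(c1ccccc1)c1ccccc1.[Br-]
Why: Only the primary, polyene-conjugated allylic alcohol ionises and PPh3 traps the cation at its primary terminus (SN1-type phosphonium salt formation), leaving the non-allylic tertiary alcohol, the prenyl group and C2 untouched.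

**Union and end game**

Step 15
Reactants: 31 chain-end phosphonium bromide; 18 ring-end aldehyde ester
Product: 33 ethyl (2E)-4-[(1R)-3-[(1E,3E,5E,7E,9E,11E,13E,15E,17E,19E,21E,23S)-23-(2-hydroxypropan-2-yl)-3,7,12,16,20,26-hexamethylheptacosa-1,3,5,7,9,11,13,15,17,19,21,25-dodecaen-1-yl]-2,2,4-trimethylcyclohex-3-en-1-yl]-2-methylbut-2-enoate, via phosphorus ylide 32 (not isolated)
Conditions: 1,2-epoxybutane/EtOH, reflux, dark, argon; then heptane, reflux (Z to E), crystallise
Reagents that add atoms: ring-end aldehyde ester (18), O=C/C(C)=C/C=C/C=C(C)/C=C/C=C(C)/C=C/C1=C(C)CC[C@H](C/C=C(\C)C(=O)OCC)C1(C)C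
Why: Wittig olefination of a polyenal with a polyenyl ylide forms C11=C12 as in industrial carotenoid couplings, the free tertiary alcohol is tolerated under the base-free conditions, and the unhindered Z isomer equilibrates thermally to all-E.

Step 16
Reactants: 33 ethyl ester of the target
Product: 34 (2E)-4-[(1R)-3-[(1E,3E,5E,7E,9E,11E,13E,15E,17E,19E,21E,23S)-23-(2-hydroxypropan-2-yl)-3,7,12,16,20,26-hexamethylheptacosa-1,3,5,7,9,11,13,15,17,19,21,25-dodecaen-1-yl]-2,2,4-trimethylcyclohex-3-en-1-yl]-2-methylbut-2-en-1-ol (the target, 2S,2'R)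
Conditions: iBu2AlH (4 equiv), CH2Cl2, −78 °C, 1 h; aq. KNaC4H4O6
Reagents that add atoms: none
Why: Hydride 1,2-reduction of the conjugated ester to the allylic alcohol at low temperature leaves the polyene, both stereocentres and the tertiary alkoxide untouched.

**Compound list**
1 | (4R)-limonene 1,2-oxide (cis/trans mixture) | CC12OC1C[C@@H](CC2)C(=C)C | starting material
2 | (4R)-1-methyl-4-(prop-1-en-2-yl)cyclohexane-1,2-diol | CC1(O)C(O)C[C@@H](CC1)C(=C)C | intermediate
3 | (3R)-6-oxo-3-(prop-1-en-2-yl)heptanal | CC(=O)CC[C@H](CC=O)C(C)=C | intermediate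
4 | ethyl 2-(triphenyl-λ5-phosphanylidene)propanoate | CCOC(=O)C(C)=P(c1ccccc1)(c1ccccc1)c1ccccc1 | starting material
5 | ethyl (2E,5R)-2-methyl-8-oxo-5-(prop-1-en-2-yl)non-2-enoate | CC(=O)CC[C@H](C/C=C(\C)C(=O)OCC)C(C)=C | intermediate
6 | ethynylmagnesium bromide | C#C[Mg]Br | starting material
7 | ethyl (2E,5R)-8-hydroxy-2,8-dimethyl-5-(prop-1-en-2-yl)dec-2-en-9-ynoate | C#CC(C)(O)CC[C@H](C/C=C(\C)C(=O)OCC)C(C)=C | intermediate
8 | 2-methoxypropene | COC(C)=C | starting material
9 | ethyl (2E,5R)-2,8-dimethyl-5-(prop-1-en-2-yl)-8-(prop-1-en-2-yloxy)dec-2-en-9-ynoate | C#CC(C)(OC(C)=C)CC[C@H](C/C=C(\C)C(=O)OCC)C(C)=C | intermediate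
10 | ethyl (2E,5R)-2,8-dimethyl-12-oxo-5-(prop-1-en-2-yl)trideca-2,8,9-trienoate | CC(=O)CC=C=C(C)CC[C@H](C/C=C(\C)C(=O)OCC)C(C)=C | intermediate
11 | ethyl (2E,5R,10E)-2,8-dimethyl-12-oxo-5-(prop-1-en-2-yl)trideca-2,8,10-trienoate | CC(=O)/C=C/C=C(C)CC[C@H](C/C=C(\C)C(=O)OCC)C(C)=C | intermediate
12 | ethyl (2E)-2-methyl-4-[(1R)-2,2,4-trimethyl-3-[(1E)-3-oxobut-1-en-1-yl]cyclohex-3-en-1-yl]but-2-enoate | CC(=O)/C=C/C1=C(C)CC[C@H](C/C=C(\C)C(=O)OCC)C1(C)C | intermediate
13 | vinylmagnesium bromide | C=C[Mg]Br | starting material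
14 | ethyl (2E)-4-[(1R)-3-[(1E)-3-hydroxy-3-methylpenta-1,4-dien-1-yl]-2,2,4-trimethylcyclohex-3-en-1-yl]-2-methylbut-2-enoate | C=CC(C)(O)/C=C/C1=C(C)CC[C@H](C/C=C(\C)C(=O)OCC)C1(C)C | intermediate
15 | [(2E,4E)-5-[(5R)-5-[(2E)-4-ethoxy-3-methyl-4-oxobut-2-en-1-yl]-2,6,6-trimethylcyclohex-1-en-1-yl]-3-methylpenta-2,4-dien-1-yl]triphenylphosphonium bromide | c1ccccc1[P+](c1ccccc1)(c1ccccc1)C/C=C(C)/C=C/C1=C(C)CC[C@H](C/C=C(\C)C(=O)OCC)C1(C)C.[Br-] | intermediate
16 | (2E,4E,6E)-2,7-dimethylocta-2,4,6-trienedial | O=C/C(C)=C/C=C/C=C(C)/C=O | starting material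
17 | ylide of 15 | c1ccccc1P(c1ccccc1)(c1ccccc1)=C/C=C(C)/C=C/C1=C(C)CC[C@H](C/C=C(\C)C(=O)OCC)C1(C)C | intermediate
18 | ethyl (2E)-2-methyl-4-[(1R)-2,2,4-trimethyl-3-[(1E,3E,5E,7E,9E,11E)-3,7,12-trimethyl-13-oxotrideca-1,3,5,7,9,11-hexaen-1-yl]cyclohex-3-en-1-yl]but-2-enoate | O=C/C(C)=C/C=C/C=C(C)/C=C/C=C(C)/C=C/C1=C(C)CC[C@H](C/C=C(\C)C(=O)OCC)C1(C)C | intermediate
19 | 6-methylhept-5-en-2-one | CC(=O)CCC=C(C)C | starting material
20 | trimethyl[(6-methylhepta-2,5-dien-2-yl)oxy]silane | CC(O[Si](C)(C)C)=CCC=C(C)C | intermediate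
21 | rac-3-bromo-6-methylhept-5-en-2-one | CC(=O)C(Br)CC=C(C)C | intermediate
22 | (2E)-3-methylpent-2-en-4-yn-1-ol | C#C/C(C)=C/CO | starting material
23 | [(2E)-3-methylpent-2-en-4-yn-1-yl]triphenylphosphonium bromide | C#C/C(C)=C/C[P+](c1ccccc1)(c1ccccc1)c1ccccc1.[Br-] | intermediate
24 | (2E)-3-methyl-4-oxobut-2-en-1-yl acetate | O=C/C(C)=C/COC(C)=O | starting material
25 | ylide of 23 | C#C/C(C)=C/C=P(c1ccccc1)(c1ccccc1)c1ccccc1 | intermediate
26 | (2E,4E,6E)-3,7-dimethylnona-2,4,6-trien-8-yn-1-yl acetate | C#C/C(C)=C/C=C/C(C)=C/COC(C)=O | intermediate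
27 | chlorobis(cyclopentadienyl)[(1E,3E,5E,7E)-9-acetoxy-3,7-dimethylnona-1,3,5,7-tetraen-1-yl]zirconium (rings drawn σ-bonded) | Cl[Zr](C1C=CC=C1)(C1C=CC=C1)/C=C/C(C)=C/C=C/C(C)=C/COC(C)=O | intermediate
28 | (2E,4E,6E,8E,10S)-10-acetyl-3,7,13-trimethyltetradeca-2,4,6,8,12-pentaen-1-yl acetate | CC(C)=CC[C@@H](/C=C/C(C)=C/C=C/C(C)=C/COC(C)=O)C(C)=O | intermediate
29 | methylmagnesium bromide | C[Mg]Br | starting material
30 | (2E,4E,6E,8E,10S)-10-(2-hydroxypropan-2-yl)-3,7,13-trimethyltetradeca-2,4,6,8,12-pentaen-1-ol | CC(C)=CC[C@@H](/C=C/C(C)=C/C=C/C(C)=C/CO)C(C)(C)O | intermediate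
31 | [(2E,4E,6E,8E,10S)-10-(2-hydroxypropan-2-yl)-3,7,13-trimethyltetradeca-2,4,6,8,12-pentaen-1-yl]triphenylphosphonium bromide | CC(C)=CC[C@@H](/C=C/C(C)=C/C=C/C(C)=C/C[P+](c1ccccc1)(c1ccccc1)c1ccccc1)C(C)(C)O.[Br-] | intermediate
32 | ylide of 31 | CC(C)=CC[C@@H](/C=C/C(C)=C/C=C/C(C)=C/C=P(c1ccccc1)(c1ccccc1)c1ccccc1)C(C)(C)O | intermediate
33 | ethyl ester of the target (side-chain CO2Et in place of CH2OH; full name in step 15) | CC(C)=CC[C@@H](/C=C/C(C)=C/C=C/C(C)=C/C=C/C(C)=C/C=C/C=C(C)/C=C/C=C(C)/C=C/C1=C(C)CC[C@H](C/C=C(\C)C(=O)OCC)C1(C)C)C(C)(C)O | intermediate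
34 | CNP0286110.1, (2S,2'R) C50 carotenoid (full name in step 16) | CC(C)=CC[C@@H](/C=C/C(C)=C/C=C/C(C)=C/C=C/C(C)=C/C=C/C=C(C)/C=C/C=C(C)/C=C/C1=C(C)CC[C@H](C/C=C(\C)CO)C1(C)C)C(C)(C)O | target

**Totals**
Total step count: 16. Longest linear sequence: 10 steps (steps 1–8, 15, 16).

**Three steps most likely to fail, each with one fallback**

Step 12 (key coupling). The tetraenylzirconium 27 or its allylic acetate may not survive the nickel cycle, and the methyl ketone may give a lower ee than aryl ketones. The fallback sets out from 21 and 22 and comes back at 30. It makes the same bond at the C6 stage, on a dienylzirconium that has no allylic ester, and lengthens the chain afterwards. 22 is silylated (TBSCl, imidazole, CH2Cl2) to tert-butyldimethylsilyl ether F1. Cp2Zr(H)Cl turns this into dienylzirconocene chloride F2, which is coupled with 21 under the NiCl2(dme)/bis(oxazoline) system of step 12 to give (3S)-ketone F3. MeMgBr/CeCl3 then gives tertiary alcohol F4. PPh3·HBr in MeOH removes the silyl group and gives C15 phosphonium bromide F5, whose ylide F6 (1,2-epoxybutane, reflux) olefinates 24 to hydroxy acetate F7. K2CO3 in MeOH then gives 30.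

Step 5 (cyclisation). The C1' cation sits next to the C2'–H centre, so a 1,2-hydride shift or elimination–reprotonation could erode C2' or give a five-membered ring. The fallback sets out from 11 and comes back at 12. It closes the ring through a mercurinium ion, which never becomes a free cation. 11 is treated with Hg(OTf)2·PhNMe2 (MeNO2, −20 °C), only the electron-rich isopropenyl group is activated, and aq. NaCl gives organomercury chloride F8. Its C–Hg bond is reduced with Bu3SnH (THF, rt) to 12. Any ring double-bond isomer is then moved into conjugation with a trace of TsOH; this passes through the C5' cation, which is remote from C2'.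

Step 14 (phosphonium salt from the diol). The pentaenyl cation has density at C3, next to the carbon bearing the tertiary carbinol, so loss of acetone (retro-Prins fragmentation) or HBr addition to the prenyl group could compete. The fallback sets out from 30 and comes back at 33; it avoids acid and the phosphonium salt altogether. Mitsunobu reaction of 30 with 1-phenyl-1H-tetrazole-5-thiol (PPh3, DIAD, THF, 0 °C) gives tetrazolyl sulfide F9. (NH4)6Mo7O24 (10 mol%) with H2O2 in EtOH at 0 °C oxidises it to tetrazolyl sulfone F10. KN(SiMe3)2 (2.2 equiv, THF, −78 °C) and aldehyde 18 then give 33 directly by Julia–Kocienski olefination.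

**Further compounds**
F1 | step 12 | tert-butyldimethyl{[(2E)-3-methylpent-2-en-4-yn-1-yl]oxy}silane | C#C/C(C)=C/CO[Si](C)(C)C(C)(C)C
F2 | step 12 | chlorobis(cyclopentadienyl)[(1E,3E)-5-(tert-butyldimethylsilyloxy)-3-methylpenta-1,3-dien-1-yl]zirconium | Cl[Zr](C1C=CC=C1)(C1C=CC=C1)/C=C/C(C)=C/CO[Si](C)(C)C(C)(C)C
F3 | step 12 | (3S,4E,6E)-8-(tert-butyldimethylsilyloxy)-6-methyl-3-(3-methylbut-2-en-1-yl)octa-4,6-dien-2-one | CC(C)=CC[C@@H](/C=C/C(C)=C/CO[Si](C)(C)C(C)(C)C)C(C)=O
F4 | step 12 | (3S,4E,6E)-8-(tert-butyldimethylsilyloxy)-2,6-dimethyl-3-(3-methylbut-2-en-1-yl)octa-4,6-dien-2-ol | CC(C)=CC[C@@H](/C=C/C(C)=C/CO[Si](C)(C)C(C)(C)C)C(C)(C)O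
F5 | step 12 | [(2E,4E,6S)-7-hydroxy-3,7-dimethyl-6-(3-methylbut-2-en-1-yl)octa-2,4-dien-1-yl]triphenylphosphonium bromide | CC(C)=CC[C@@H](/C=C/C(C)=C/C[P+](c1ccccc1)(c1ccccc1)c1ccccc1)C(C)(C)O.[Br-]
F6 | step 12 | ylide of F5 | CC(C)=CC[C@@H](/C=C/C(C)=C/C=P(c1ccccc1)(c1ccccc1)c1ccccc1)C(C)(C)O
F7 | step 12 | (2E,4E,6E,8E,10S)-10-(2-hydroxypropan-2-yl)-3,7,13-trimethyltetradeca-2,4,6,8,12-pentaen-1-yl acetate | CC(C)=CC[C@@H](/C=C/C(C)=C/C=C/C(C)=C/COC(C)=O)C(C)(C)O
F8 | step 5 | chloro{[(6R)-6-[(2E)-4-ethoxy-3-methyl-4-oxobut-2-en-1-yl]-1,3-dimethyl-2-[(1E)-3-oxobut-1-en-1-yl]cyclohex-2-en-1-yl]methyl}mercury (both C1 epimers) | CC(=O)/C=C/C1=C(C)CC[C@H](C/C=C(\C)C(=O)OCC)C1(C)C[Hg]Cl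
F9 | step 14 | 5-{[(2E,4E,6E,8E,10S)-10-(2-hydroxypropan-2-yl)-3,7,13-trimethyltetradeca-2,4,6,8,12-pentaen-1-yl]sulfanyl}-1-phenyl-1H-tetrazole | CC(C)=CC[C@@H](/C=C/C(C)=C/C=C/C(C)=C/CSc1nnnn1-c1ccccc1)C(C)(C)O
F10 | step 14 | 5-{[(2E,4E,6E,8E,10S)-10-(2-hydroxypropan-2-yl)-3,7,13-trimethyltetradeca-2,4,6,8,12-pentaen-1-yl]sulfonyl}-1-phenyl-1H-tetrazole | CC(C)=CC[C@@H](/C=C/C(C)=C/C=C/C(C)=C/CS(=O)(=O)c1nnnn1-c1ccccc1)C(C)(C)O
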